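**Retrosynthetic overview**

1. Target 25 ⇐ exo-selective Markovnikov hydration of the norbornene C=C of 23 ⇐ intramolecular Diels–Alder reaction of triene 22 (a 1-alkyl-2-isopropylcyclopentadiene tethered to a vinyl group on ring D).
2. Enabling feature: rings A and B form a bicyclo[2.2.1]heptane whose quaternary bridgehead (common to A, B and C) and the adjacent ring-B/C methine also belong to ring C. Cutting the bridgehead–methine bond (which completes ring C) and the bond from the other bridgehead CH to the ring-B CH2 reveals ring A as a cyclopentadiene and the CH–CH2 unit as a vinyl group, joined by the four ring-C atoms CH2–CH2–C(CH3)–CH.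
3. 22 ⇐ iodide 16 + 3-ethoxycyclopent-2-en-1-one (Stork–Danheiser alkylation, isopropyl addition with carbonyl transposition, reduction, dehydration); ring A arrives as a preformed five-membered ring.
4. Ring D ⇐ enantiospecific bromonium cyclization of bromochloride 8 ⇐ catalytic enantioselective bromochlorination of allylic alcohol 4 ⇐ but-3-yn-1-ol.
5. Order of ring formation: D (step 6); A attached preformed (step 13); B and C closed together in step 16, where the bond that completes ring C is made and after which no ring is formed.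

Key step: step 16

Remark: TBDPS = tert-butyldiphenylsilyl and TBDPSO = its silyloxy group. Rings are lettered A (five-membered ring with the isopropyl carbinol), B (the other five-membered ring of the bicyclo[2.2.1]heptane), C (central cyclohexane) and D (bromocyclohexane). Compounds 18–21 are epimer mixtures at the sp3 carbon(s) of the five-membered ring, all converging on 22. The ligand enantiomer in step 3 is the one that delivers the (2S,3R) bromochloride.

**Route**

Step 1
Reactants: 1 but-3-yn-1-ol
Product: 2 tert-butyl(but-3-yn-1-yloxy)diphenylsilane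
Conditions: TBDPSCl, imidazole, DMF, rt
Reagents that add atoms: tert-butyl(chloro)diphenylsilane CC(C)(C)[Si](Cl)(c1ccccc1)c1ccccc1
Why: Standard silylation of a primary alcohol; the robust TBDPS ether masks the later attachment point of ring A through steps 2–10.

Step 2
Reactants: 2 tert-butyl(but-3-yn-1-yloxy)diphenylsilane
Product: 4 (2E)-5-(TBDPSO)-3-methylpent-2-en-1-ol, via alkenyldimethylalane 3 (not isolated)
Conditions: Me3Al, Cp2ZrCl2 (cat.), CH2Cl2, 0 °C to rt; then n-BuLi, −78 °C; (CH2O)n, THF, to rt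
Reagents that add atoms: trimethylaluminium C[Al](C)C; paraformaldehyde (as formaldehyde) C=O
Why: Zr-catalysed carboalumination adds CH3 and Al syn and regioselectively across the terminal alkyne, and hydroxymethylation of the alkenyl aluminate proceeds with retention, which fixes the E alkene (chain trans to CH2OH) that later encodes the ring-D relative configuration.

Step 3
Reactants: 4 (2E)-5-(TBDPSO)-3-methylpent-2-en-1-ol
Product: 5 (2S,3R)-2-bromo-3-chloro-5-(TBDPSO)-3-methylpentan-1-ol
Conditions: NBS, ClTi(Oi-Pr)3, chiral tridentate Schiff-base ligand (20 mol %), hexanes, −20 °C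
Reagents that add atoms: N-bromosuccinimide O=C1CCC(=O)N1Br; chlorotitanium triisopropoxide CC(C)O[Ti](Cl)(OC(C)C)OC(C)C
Why: Titanium/Schiff-base-catalysed enantioselective bromochlorination of an allylic alcohol: the Ti-bound alkoxide directs anti addition of Br+ to the carbon next to CH2OH and of chloride to the tertiary carbon, and the ligand selects the alkene face, setting both stereocentres.

Step 4
Reactants: 5 (2S,3R)-2-bromo-3-chloro-5-(TBDPSO)-3-methylpentan-1-ol
Product: 6 (2S,3R)-2-bromo-3-chloro-5-(TBDPSO)-3-methylpentyl trifluoromethanesulfonate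
Conditions: Tf2O, 2,6-lutidine, CH2Cl2, −78 °C; used directly
Reagents that add atoms: trifluoromethanesulfonic anhydride O=S(=O)(OS(=O)(=O)C(F)(F)F)C(F)(F)F
Why: O-Sulfonylation leaves both stereocentres untouched and provides a leaving group strong enough for SN2 at the β-branched, bromide-flanked primary carbon.

Step 5
Reactants: 6 (2S,3R)-2-bromo-3-chloro-5-(TBDPSO)-3-methylpentyl trifluoromethanesulfonate; 7 ethyl (2E)-3-ethoxybut-2-enoate
Product: 8 ethyl (2E,6S,7R)-6-bromo-7-chloro-3-ethoxy-7-methyl-9-(TBDPSO)non-2-enoate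
Conditions: 7, LDA, THF, −78 °C; then 6, DMPU, −78 to −40 °C
Reagents that add atoms: none
Why: γ-Deprotonation of the β-ethoxycrotonate gives a dienolate that is alkylated at its γ-carbon by the primary triflate (vinylogous-ester alkylation, an acetoacetate-dianion equivalent); the halogen-bearing stereocentres are not involved.

Step 6
Reactants: 8 ethyl (2E,6S,7R)-6-bromo-7-chloro-3-ethoxy-7-methyl-9-(TBDPSO)non-2-enoate
Product: 10 ethyl (1S,2S,3S)-3-bromo-2-methyl-6-oxo-2-[2-(TBDPSO)ethyl]cyclohexane-1-carboxylate, via cyclic enol ether 9 (not isolated)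
Conditions: (CF3)2CHOH, K2CO3, 0 °C to rt; then 1 M HCl, THF, rt
Reagents that add atoms: water O
Why: Solvolytic ionization of the tertiary chloride with anchimeric assistance by the vicinal bromine regenerates the bromonium ion enantiospecifically, and 6-endo capture at its tertiary carbon by the α-carbon of the β-ethoxyacrylate (cation–olefin cyclization through a chair, O-alkylation blocked by the O-ethyl group) closes ring D with net retention at the quaternary centre and equatorial bromine; acid hydrolysis unveils the β-keto ester and lets the ester settle equatorial.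

Step 7
Reactants: 10 ethyl (1S,2S,3S)-3-bromo-2-methyl-6-oxo-2-[2-(TBDPSO)ethyl]cyclohexane-1-carboxylate
Product: 11 ethyl (1S,2S,3S,6R)-3-bromo-6-hydroxy-2,6-dimethyl-2-[2-(TBDPSO)ethyl]cyclohexane-1-carboxylate
Conditions: MeMgCl, anhydrous CeCl3, THF, −78 to −20 °C
Reagents that add atoms: methylmagnesium chloride C[Mg]Cl
Why: Cerium-mediated Grignard addition to the ketone of an enolizable β-dicarbonyl compound, chemoselective over the ester; axial attack is blocked by the 1,3-syn-axial ring methyl group, so methyl enters equatorially and the hydroxyl becomes axial as in the target.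

Step 8
Reactants: 11 ethyl (1S,2S,3S,6R)-3-bromo-6-hydroxy-2,6-dimethyl-2-[2-(TBDPSO)ethyl]cyclohexane-1-carboxylate
Product: 12 (1R,2R,3S,4S)-4-bromo-2-(hydroxymethyl)-1,3-dimethyl-3-[2-(TBDPSO)ethyl]cyclohexan-1-ol
Conditions: DIBAL-H, CH2Cl2, −78 to 0 °C; Rochelle salt work-up
Reagents that add atoms: none
Why: Hydride reduction of the ester to the primary alcohol; the hindered secondary bromide, the silyl ether and all stereocentres are inert to DIBAL-H.

Step 9
Reactants: 12 (1R,2R,3S,4S)-4-bromo-2-(hydroxymethyl)-1,3-dimethyl-3-[2-(TBDPSO)ethyl]cyclohexan-1-ol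
Product: 13 (1S,2S,3S,6R)-3-bromo-6-hydroxy-2,6-dimethyl-2-[2-(TBDPSO)ethyl]cyclohexane-1-carbaldehyde
Conditions: TEMPO (cat.), PhI(OAc)2, CH2Cl2, rt
Reagents that add atoms: none
Why: Oxoammonium oxidation is selective for the primary alcohol (the tertiary one cannot be oxidized) and is near neutral, so neither epimerization of the equatorial formyl group nor retro-aldol cleavage is expected.

Step 10
Reactants: 13 (1S,2S,3S,6R)-3-bromo-6-hydroxy-2,6-dimethyl-2-[2-(TBDPSO)ethyl]cyclohexane-1-carbaldehyde
Product: 14 (1R,2S,3S,4S)-4-bromo-2-ethenyl-1,3-dimethyl-3-[2-(TBDPSO)ethyl]cyclohexan-1-ol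
Conditions: Ph3PCH3Br, KHMDS, THF, 0 °C; then 13, −78 to 0 °C
Reagents that add atoms: methyltriphenylphosphonium bromide C[P+](c1ccccc1)(c1ccccc1)c1ccccc1.[Br-]
Why: Wittig methylenation of the aldehyde with excess salt-free ylide at low temperature installs the dienophile; the stereocentre next to the aldehyde keeps its thermodynamically preferred equatorial substituent.

Step 11
Reactants: 14 (1R,2S,3S,4S)-4-bromo-2-ethenyl-1,3-dimethyl-3-[2-(TBDPSO)ethyl]cyclohexan-1-ol
Product: 15 (1R,2S,3S,4S)-4-bromo-2-ethenyl-3-(2-hydroxyethyl)-1,3-dimethylcyclohexan-1-ol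
Conditions: TBAF, THF, rt
Reagents that add atoms: none
Why: Fluoride-induced desilylation frees the primary alcohol; the hindered secondary bromide does not undergo substitution or elimination under these conditions.

Step 12
Reactants: 15 (1R,2S,3S,4S)-4-bromo-2-ethenyl-3-(2-hydroxyethyl)-1,3-dimethylcyclohexan-1-ol
Product: 16 (1R,2S,3S,4S)-4-bromo-2-ethenyl-3-(2-iodoethyl)-1,3-dimethylcyclohexan-1-ol
Conditions: I2, PPh3, imidazole, CH2Cl2, 0 °C
Reagents that add atoms: iodine II
Why: Appel-type iodination converts only the primary alcohol; the tertiary alcohol is too hindered to form the alkoxyphosphonium salt.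

Step 13
Reactants: 16 (1R,2S,3S,4S)-4-bromo-2-ethenyl-3-(2-iodoethyl)-1,3-dimethylcyclohexan-1-ol; 17 3-ethoxycyclopent-2-en-1-one
Product: 18 5-{2-[(1S,2S,3R,6S)-6-bromo-2-ethenyl-3-hydroxy-1,3-dimethylcyclohexyl]ethyl}-3-ethoxycyclopent-2-en-1-one
Conditions: 17 (3 equiv), LDA, THF, −78 °C; then 16, HMPA, −78 to 0 °C
Reagents that add atoms: none
Why: Stork–Danheiser kinetic α′-alkylation of the vinylogous-ester enolate by the primary iodide (excess enolate absorbs the tertiary OH; the resulting alkoxide is trans-1,3 to the side chain and cannot reach the iodide); the new sp3 centre is inconsequential.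

Step 14
Reactants: 18 5-{2-[(1S,2S,3R,6S)-6-bromo-2-ethenyl-3-hydroxy-1,3-dimethylcyclohexyl]ethyl}-3-ethoxycyclopent-2-en-1-one
Product: 20 4-{2-[(1S,2S,3R,6S)-6-bromo-2-ethenyl-3-hydroxy-1,3-dimethylcyclohexyl]ethyl}-3-(propan-2-yl)cyclopent-2-en-1-one, via tertiary allylic alcohol 19 (not isolated)
Conditions: i-PrMgCl, CeCl3, THF, −78 to 0 °C; then 1 M HCl, THF, rt
Reagents that add atoms: isopropylmagnesium chloride CC(C)[Mg]Cl; water O
Why: Second half of the Stork–Danheiser sequence: 1,2-addition to the vinylogous ester, then acid hydrolysis and dehydration transpose the carbonyl and place the isopropyl group on the ring carbon next to the one that carries the tether.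

Step 15
Reactants: 20 4-{2-[(1S,2S,3R,6S)-6-bromo-2-ethenyl-3-hydroxy-1,3-dimethylcyclohexyl]ethyl}-3-(propan-2-yl)cyclopent-2-en-1-one
Product: 22 (1R,2S,3S,4S)-4-bromo-2-ethenyl-1,3-dimethyl-3-{2-[2-(propan-2-yl)cyclopenta-1,3-dien-1-yl]ethyl}cyclohexan-1-ol, via cyclopentenol 21 (not isolated)
Conditions: NaBH4, CeCl3·7H2O, MeOH, −20 °C; then crude 21, PPTS (cat.), benzene, 40 °C
Reagents that add atoms: none
Why: Luche 1,2-reduction followed by mild acid dehydration through the allyl cation should give the cyclopentadiene (equilibrating [1,5]-H-shift isomers, drawn as the 1-alkyl-2-isopropyl isomer); the non-allylic tertiary alcohol on ring D ionizes far more slowly.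

Step 16
Reactants: 22 (1R,2S,3S,4S)-4-bromo-2-ethenyl-1,3-dimethyl-3-{2-[2-(propan-2-yl)cyclopenta-1,3-dien-1-yl]ethyl}cyclohexan-1-ol
Product: 23 tetracyclic Diels–Alder adduct (target skeleton with a C=C in ring A between the isopropyl-bearing carbon and the adjacent CH; no carbinol in ring A; ring D as in 22)
Conditions: toluene (0.005 M, degassed), BHT, 2,6-di-tert-butylpyridine (cat.), sealed tube, 170 °C
Reagents that add atoms: none
Why: [1,5]-H shifts interconvert the cyclopentadiene isomers of 22, and only the 1-alkyl-2-isopropylcyclopenta-1,3-diene, whose tether sits on a diene terminus, can reach the vinyl group, so the mixture funnels through one concerted thermal [4+2] transition state. The closest known reaction type is the intramolecular Diels–Alder reaction of 1-(ω-alkenyl)cyclopentadienes with unactivated alkenes, which gives bridgehead-fused norbornenes. Ring C is closed by the bond from the tethered diene terminus to the internal vinyl carbon through a chair-like six-membered tether ring trans-fused to ring D, and ring B by the second σ-bond from the far diene terminus to the vinyl CH2, which turns ring A into the norbornene. The new ring-B/C methine is controlled by the ring-D stereocentres: the vinyl CH2 must lie equatorial on the nascent chair, because the alternative places it 1,3-diaxial to the ring-D methyl group. The quaternary bridgehead and the bridgehead CH are set together by the orientation that puts the small CH2 of the diene, not the isopropyl-bearing carbon, into the axial position over ring C, so the ring-D carbon ends up exo on the norbornene as in the target. The step needs tautomer, regio- and diastereofacial selectivity, secured respectively by the tether length, by the trans-diequatorial arrangement of vinyl group and side chain on ring D, and by the isopropyl group; BHT and the hindered base guard the bromide and the tertiary alcohol at 170 °C.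

Step 17
Reactants: 23 tetracyclic Diels–Alder adduct
Product: 25 CNP0362628.1 (target), via tertiary hydroperoxide 24 (not isolated)
Conditions: Mn(dpm)3 (cat.), PhSiH3, O2 (1 atm), i-PrOH/CH2Cl2, 0 °C to rt; then PPh3
Reagents that add atoms: dioxygen O=O
Why: Mukaiyama-type hydrogen-atom-transfer hydration: H adds to the CH end of the trisubstituted norbornene, and the tertiary 2-norbornyl radical (no cationic skeletal rearrangement possible) is trapped by O2 on the exo face, away from the endo hydrogens of the opposite two-carbon bridge, giving the exo alcohol with endo isopropyl; the alkyl bromide and tertiary alcohol are inert.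

**Compound list**

1 | but-3-yn-1-ol | C#CCCO | starting material
2 | tert-butyl(but-3-yn-1-yloxy)diphenylsilane | C#CCCO[Si](c1ccccc1)(c1ccccc1)C(C)(C)C | intermediate
3 | [(1E)-4-(TBDPSO)-2-methylbut-1-en-1-yl]dimethylalane | C[Al](C)/C=C(C)/CCO[Si](c1ccccc1)(c1ccccc1)C(C)(C)C | intermediate
4 | (2E)-5-(TBDPSO)-3-methylpent-2-en-1-ol | OC/C=C(C)/CCO[Si](c1ccccc1)(c1ccccc1)C(C)(C)C | intermediate
5 | (2S,3R)-2-bromo-3-chloro-5-(TBDPSO)-3-methylpentan-1-ol | Cl[C@](C)(CCO[Si](c1ccccc1)(c1ccccc1)C(C)(C)C)[C@@H](Br)CO | intermediate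
6 | (2S,3R)-2-bromo-3-chloro-5-(TBDPSO)-3-methylpentyl trifluoromethanesulfonate | Cl[C@](C)(CCO[Si](c1ccccc1)(c1ccccc1)C(C)(C)C)[C@@H](Br)COS(=O)(=O)C(F)(F)F | intermediate
7 | ethyl (2E)-3-ethoxybut-2-enoate | C/C(OCC)=C\C(=O)OCC | starting material
8 | ethyl (2E,6S,7R)-6-bromo-7-chloro-3-ethoxy-7-methyl-9-(TBDPSO)non-2-enoate | Cl[C@](C)(CCO[Si](c1ccccc1)(c1ccccc1)C(C)(C)C)[C@@H](Br)CC/C(OCC)=C\C(=O)OCC | intermediate
9 | ethyl (5S,6S)-5-bromo-2-ethoxy-6-methyl-6-[2-(TBDPSO)ethyl]cyclohex-1-ene-1-carboxylate | CCOC(=O)C1=C(OCC)CC[C@H](Br)[C@@]1(C)CCO[Si](c2ccccc2)(c2ccccc2)C(C)(C)C | intermediate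
10 | ethyl (1S,2S,3S)-3-bromo-2-methyl-6-oxo-2-[2-(TBDPSO)ethyl]cyclohexane-1-carboxylate | CCOC(=O)[C@H]1[C@](C)(CCO[Si](c2ccccc2)(c2ccccc2)C(C)(C)C)[C@@H](Br)CCC1=O | intermediate
11 | ethyl (1S,2S,3S,6R)-3-bromo-6-hydroxy-2,6-dimethyl-2-[2-(TBDPSO)ethyl]cyclohexane-1-carboxylate | CCOC(=O)[C@H]1[C@](C)(CCO[Si](c2ccccc2)(c2ccccc2)C(C)(C)C)[C@@H](Br)CC[C@@]1(C)O | intermediate
12 | (1R,2R,3S,4S)-4-bromo-2-(hydroxymethyl)-1,3-dimethyl-3-[2-(TBDPSO)ethyl]cyclohexan-1-ol | OC[C@H]1[C@](C)(CCO[Si](c2ccccc2)(c2ccccc2)C(C)(C)C)[C@@H](Br)CC[C@@]1(C)O | intermediate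
13 | (1S,2S,3S,6R)-3-bromo-6-hydroxy-2,6-dimethyl-2-[2-(TBDPSO)ethyl]cyclohexane-1-carbaldehyde | O=C[C@H]1[C@](C)(CCO[Si](c2ccccc2)(c2ccccc2)C(C)(C)C)[C@@H](Br)CC[C@@]1(C)O | intermediate
14 | (1R,2S,3S,4S)-4-bromo-2-ethenyl-1,3-dimethyl-3-[2-(TBDPSO)ethyl]cyclohexan-1-ol | C=C[C@H]1[C@](C)(CCO[Si](c2ccccc2)(c2ccccc2)C(C)(C)C)[C@@H](Br)CC[C@@]1(C)O | intermediate
15 | (1R,2S,3S,4S)-4-bromo-2-ethenyl-3-(2-hydroxyethyl)-1,3-dimethylcyclohexan-1-ol | C=C[C@H]1[C@](C)(CCO)[C@@H](Br)CC[C@@]1(C)O | intermediate
16 | (1R,2S,3S,4S)-4-bromo-2-ethenyl-3-(2-iodoethyl)-1,3-dimethylcyclohexan-1-ol | C=C[C@H]1[C@](C)(CCI)[C@@H](Br)CC[C@@]1(C)O | intermediate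
17 | 3-ethoxycyclopent-2-en-1-one | CCOC1=CC(=O)CC1 | starting material
18 | 5-{2-[(1S,2S,3R,6S)-6-bromo-2-ethenyl-3-hydroxy-1,3-dimethylcyclohexyl]ethyl}-3-ethoxycyclopent-2-en-1-one (both C-5 epimers) | C=C[C@H]1[C@](C)(CCC2CC(OCC)=CC2=O)[C@@H](Br)CC[C@@]1(C)O | intermediate
19 | 5-{2-[(1S,2S,3R,6S)-6-bromo-2-ethenyl-3-hydroxy-1,3-dimethylcyclohexyl]ethyl}-3-ethoxy-1-(propan-2-yl)cyclopent-2-en-1-ol (epimer mixture) | C=C[C@H]1[C@](C)(CCC2CC(OCC)=CC2(O)C(C)C)[C@@H](Br)CC[C@@]1(C)O | intermediate
20 | 4-{2-[(1S,2S,3R,6S)-6-bromo-2-ethenyl-3-hydroxy-1,3-dimethylcyclohexyl]ethyl}-3-(propan-2-yl)cyclopent-2-en-1-one (both C-4 epimers) | C=C[C@H]1[C@](C)(CCC2CC(=O)C=C2C(C)C)[C@@H](Br)CC[C@@]1(C)O | intermediate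
21 | 4-{2-[(1S,2S,3R,6S)-6-bromo-2-ethenyl-3-hydroxy-1,3-dimethylcyclohexyl]ethyl}-3-(propan-2-yl)cyclopent-2-en-1-ol (epimer mixture) | C=C[C@H]1[C@](C)(CCC2CC(O)C=C2C(C)C)[C@@H](Br)CC[C@@]1(C)O | intermediate
22 | (1R,2S,3S,4S)-4-bromo-2-ethenyl-1,3-dimethyl-3-{2-[2-(propan-2-yl)cyclopenta-1,3-dien-1-yl]ethyl}cyclohexan-1-ol | C=C[C@H]1[C@](C)(CCC2=C(C(C)C)C=CC2)[C@@H](Br)CC[C@@]1(C)O | intermediate
23 | tetracyclic Diels–Alder adduct: target skeleton with a C=C in ring A between the isopropyl-bearing carbon and the adjacent CH; ring C trans-fused to ring D; ring-D carbon exo on the norbornene | CC(C)C1=C[C@@H]2C[C@H]3[C@H]4[C@](C)(CC[C@@]31C2)[C@@H](Br)CC[C@@]4(C)O | intermediate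
24 | exo tertiary hydroperoxide at the isopropyl-bearing carbon of ring A (otherwise as the target) | CC(C)[C@]1(OO)C[C@@H]2C[C@H]3[C@H]4[C@](C)(CC[C@@]31C2)[C@@H](Br)CC[C@@]4(C)O | intermediate
25 | CNP0362628.1: tetracyclic bromo diol with exo tertiary carbinol and endo isopropyl in ring A, axial tertiary carbinol and equatorial bromine in ring D | CC(C)[C@]1(O)C[C@@H]2C[C@H]3[C@H]4[C@](C)(CC[C@@]31C2)[C@@H](Br)CC[C@@]4(C)O | target

**Totals and risks**

Total step count: 17. Longest linear sequence: 17 steps (from but-3-yn-1-ol; 7 and 17 are commercial building blocks).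

Most likely to fail, step 6: the bromonium ion may be lost to elimination or solvent capture before the deactivated push–pull enol ether carbon attacks, or ionization without bromine participation may erode the enantiospecificity. The fallback sets out from 8 and changes the terminating nucleophile and the mode of ionization. Dilute HCl in THF would hydrolyse the enol ether to ethyl (6S,7R)-6-bromo-7-chloro-7-methyl-3-oxo-9-(TBDPSO)nonanoate F1. SnCl4 in CH2Cl2 (−78 to 0 °C) would then chelate the keto ester as its tin enolate while assisting departure of the tertiary chloride, so that the bromonium ion is trapped at carbon in a Lewis-acid cation–olefin cyclization terminated by a β-keto ester. The route is rejoined at 10.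

Second, step 16: the unactivated vinyl group may react too slowly, so that loss of HBr, dehydration or diene dimerization at 170 °C competes, or the two tether orientations may not be discriminated well enough. The fallback sets out from 20 and activates the dienophile.
- Cross-metathesis with methyl acrylate (Hoveyda–Grubbs II) would give the (E)-acrylate analogue of 20 F2.
- Luche reduction would give its cyclopentenol F3, and PPTS dehydration the cyclopentadienyl acrylate F4.
- F4 should cyclize at or below 80 °C, the E geometry and the endo preference of the ester both favouring the exo placement of the ring-D carbon, to the adduct carrying an endo CO2Me on the ring-B CH2 carbon F5.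
- DIBAL-H at −78 °C would give the corresponding endo aldehyde F6, and stoichiometric RhCl(PPh3)3 (Tsuji–Wilkinson decarbonylation, retention) would excise the formyl group.

The route is rejoined at 23.

Third, step 7: deprotonation of the strongly enolized β-keto ester may outrun carbonyl addition, returning starting material. The fallback sets out from 10 and removes the acidic 1,3-dicarbonyl motif before the methyl addition.
- Ketalization (ethylene glycol, PPTS, benzene, reflux) would give ethyl (6S,7S,8S)-8-bromo-7-methyl-7-[2-(TBDPSO)ethyl]-1,4-dioxaspiro[4.5]decane-6-carboxylate F7.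
- DIBAL-H would reduce the ester to {(6R,7S,8S)-8-bromo-7-methyl-7-[2-(TBDPSO)ethyl]-1,4-dioxaspiro[4.5]decan-6-yl}methanol F8.
- Mild acid (PPTS, wet acetone) would release (2R,3S,4S)-4-bromo-2-(hydroxymethyl)-3-methyl-3-[2-(TBDPSO)ethyl]cyclohexan-1-one F9.
- Excess MeMgCl/CeCl3 at −78 °C would add equatorially to this simple ketone.

The route is rejoined at 12, bypassing step 8.

Further compounds
F1 | step 6 | ethyl (6S,7R)-6-bromo-7-chloro-7-methyl-3-oxo-9-(TBDPSO)nonanoate | Cl[C@](C)(CCO[Si](c1ccccc1)(c1ccccc1)C(C)(C)C)[C@@H](Br)CCC(=O)CC(=O)OCC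
F2 | step 16 | (E)-acrylate analogue of 20 (vinyl group replaced by (E)-CH=CH-CO2Me) | COC(=O)/C=C/[C@H]1[C@](C)(CCC2CC(=O)C=C2C(C)C)[C@@H](Br)CC[C@@]1(C)O
F3 | step 16 | cyclopentenol of F2 (ring ketone reduced to the allylic alcohol) | COC(=O)/C=C/[C@H]1[C@](C)(CCC2CC(O)C=C2C(C)C)[C@@H](Br)CC[C@@]1(C)O
F4 | step 16 | cyclopentadienyl acrylate (22 with (E)-CH=CH-CO2Me in place of the vinyl group) | COC(=O)/C=C/[C@H]1[C@](C)(CCC2=C(C(C)C)C=CC2)[C@@H](Br)CC[C@@]1(C)O
F5 | step 16 | adduct 23 carrying an endo CO2Me on the ring-B CH2 carbon | CC(C)C1=C[C@@H]2[C@H](C(=O)OC)[C@H]3[C@H]4[C@](C)(CC[C@@]31C2)[C@@H](Br)CC[C@@]4(C)O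
F6 | step 16 | adduct 23 carrying an endo CHO on the ring-B CH2 carbon | CC(C)C1=C[C@@H]2[C@H](C=O)[C@H]3[C@H]4[C@](C)(CC[C@@]31C2)[C@@H](Br)CC[C@@]4(C)O
F7 | step 7 | ethyl (6S,7S,8S)-8-bromo-7-methyl-7-[2-(TBDPSO)ethyl]-1,4-dioxaspiro[4.5]decane-6-carboxylate | CCOC(=O)[C@H]1[C@](C)(CCO[Si](c2ccccc2)(c2ccccc2)C(C)(C)C)[C@@H](Br)CCC13OCCO3
F8 | step 7 | {(6R,7S,8S)-8-bromo-7-methyl-7-[2-(TBDPSO)ethyl]-1,4-dioxaspiro[4.5]decan-6-yl}methanol | OC[C@H]1[C@](C)(CCO[Si](c2ccccc2)(c2ccccc2)C(C)(C)C)[C@@H](Br)CCC13OCCO3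
F9 | step 7 | (2R,3S,4S)-4-bromo-2-(hydroxymethyl)-3-methyl-3-[2-(TBDPSO)ethyl]cyclohexan-1-one | OC[C@H]1[C@](C)(CCO[Si](c2ccccc2)(c2ccccc2)C(C)(C)C)[C@@H](Br)CCC1=O
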